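The coupling partner was what I followed through these flasks, as a possible limiting reagent.

| setting | noon | spring | midnight | Sunday's | Monday's | Friday's | Wednesday's | Tuesday's |
|---|---|---|---|---|---|---|---|---|
| starting material | 0.015 M | 0.026 M | 0.020 M | 0.020 M | 0.020 M | 0.040 M | 0.020 M | 0.020 M |
| second substrate | 0.020 M | 0.020 M | 0.020 M | 0.0200 M | 0.0200 M | 0.0200 M | 0.0200 M | 0.0200 M |
| coupling partner | 0.020 M | 0.020 M | 0.020 M | 0.0200 M | 0.0200 M | 0.0200 M | 0.0200 M | 0.0200 M |
| protic impurity | 2 mM | 2 mM | 1.8 mM | 2.00 mM | 2.00 mM | 2.00 mM | 0.600 mM | 8.00 mM |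
| free catalyst | 0.50 mM | 0.50 mM | 0.50 mM | 0.50 mM | 0.50 mM | 0.50 mM | 0.25 mM | 0.50 mM |
| temperature | 8 °C | 35 °C | 8 °C | −5 °C | 25 °C | 45 °C | 25 °C | 25 °C |
| remark | run made earlier | run made earlier | run made earlier |  |  |  |  |  |
| time |  |  |  | 10 h | 10 h | 10 h | 10 h | 10 h |

| run | time / h | target / % |
|---|---|---|
| noon | 1.33 | 9.1 |
| noon | 2.00 | 12.5 |
| noon | 3.00 | 18.4 |
| noon | 5.00 | 27.2 |
| noon | 8.00 | 36.6 |
| noon | 12.0 | 46.0 |
| noon | 20.0 | 55.3 |
| spring | 0.250 | 7.7 |
| spring | 0.667 | 19.1 |
| spring | 1.33 | 29.6 |
| spring | 2.00 | 36.9 |
| spring | 2.50 | 38.6 |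
| spring | 4.00 | 43.1 |
| spring | 5.00 | 43.8 |
| midnight | 1.50 | 7.5 |
| midnight | 5.00 | 21.9 |
| midnight | 8.00 | 32.8 |
| midnight | 12.0 | 41.9 |
| midnight | 20.0 | 49.1 |

(readings scatter by 0.5 percentage points)

- all flasks from highest to lowest amount of target, in percent of the starting material charged, at 10 h (Sunday's / Monday's / Friday's / Wednesday's / Tuesday's)
- the amount of target, in percent of the starting material charged of the flask you put first, at 10 h
- the amount of target, in percent of the starting material charged of the flask you put last, at 10 h

- the numbers in the tables scatter by 0.5 percentage points (one standard deviation)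
- no earlier run changes the charge of free catalyst; that part of a forecast is a guess

The spring run had flattened at 43.8 % of its starting material, which was 11.4 mM of target, less than the 0.020 M of coupling partner charged. So I supposed that the rest of the coupling partner had gone to the second substrate, and that each substrate lost the same fraction of itself. That gave my rule, the even-split ceiling: c(coupling partner) divided by the sum of c(starting material) and c(second substrate), which for Monday's came to 50.0 %.

The same sum gave 43.5 % for the spring run, close to its reading, and 57.1 % for the noon run, which was still rising at 55.3 %. But a ceiling says nothing of speed. The midnight run, at 8 °C and with nearly Sunday's charge, had reached 41.9 % by 12.0 h, so I expected colder Sunday's to lie far below its ceiling. Monday's, at 25 °C, I expected near its ceiling and ahead of Friday's, whose ceiling was lower at 33.3 %. The earlier runs held the protic impurity near 2 mM, so Tuesday's 8.00 mM and Wednesday's 0.600 mM lay outside them, and I could not place those two flasks.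

The forecast read the stall differently: “Yields then stall short of full conversion, which points to catalyst death”. It gave Wednesday's > Monday's > Friday's > Sunday's > Tuesday's, with 53 % (45 % to 62 %) for the first flask and 14.5 % (10 % to 19 %) for the last.

The flasks gave Monday's > Wednesday's > Tuesday's > Friday's > Sunday's, with 50.8 % for Monday's, 17.4 % for Sunday's and 43.5 % for Tuesday's.

    starting material + free catalyst ⇌ catalyst intermediate A (K = 1200 /M, k = 27.0 /M/min, Ea = 50.0 kJ/mol, ΔH = 29.0 kJ/mol)
    coupling partner + catalyst intermediate A → free catalyst + target (k = 13.0 /M/min, Ea = 47.0 kJ/mol)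
    second substrate + free catalyst ⇌ catalyst intermediate B (K = 230 /M, k = 24.0 /M/min, Ea = 50.0 kJ/mol, ΔH = 14.0 kJ/mol)
    coupling partner + catalyst intermediate B → free catalyst + second product (k = 40.0 /M/min, Ea = 59.0 kJ/mol)
    starting material + protic impurity → quenched substrate (k = 0.990 /M/min, Ea = 70.0 kJ/mol)
    (constants at 25 °C)

In Monday's the coupling partner went through catalyst intermediate A to target and through catalyst intermediate B to second product, and at 10.0 h 0.808 % of it remained, with 0.00967 M of second product and 50.8 % of target against the ceiling of 50.0 %. Friday's ran the same two steps, and at 10.0 h its coupling partner stood at 0 %, with target at 34.4 % against its ceiling of 33.3 %.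

The readings come from a simulation for substances that don't exist, noise included.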